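## Retrosynthetic overview
1. Ring C (pyranone) is closed last, by acid cyclodehydration of an o‑oxygenated aryl 1,3‑diketone in the same operation that removes all protecting groups.
2. Ring D (oxepine) is closed just before that, by an intramolecular Claisen condensation (flavone C2–C3 bond) between a ring‑A aryl ketone enolate and the ring‑B methyl ester.
3. The ketone comes from a ring‑A aryllithium (phloroglucinol tris‑MOM ether, two lithiation/prenylation rounds) and a chiral aldehyde that already carries ring B.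
4. The aldehyde comes from an (S)‑α‑hydroxy ester. Mitsunobu inversion with a bromophenol makes the aryl–O–C* bond, MeMgBr builds CMe2OH, Br/Li exchange with ClCO2Me brings in C2, and alkene cleavage unmasks C4.
5. The stereocentre comes from ketoreductase reduction of achiral ethyl 2‑oxohex‑5‑enoate. Ring order: A and B are bought, then D, then C.

Assumption: the stereocentre of the given SMILES is read as (R), and (S)‑selective ketoreductase preparations and but‑3‑enylmagnesium bromide solution are taken as purchasable.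

Abbreviations:
- MOM = CH2OCH3
- TES = SiEt3
- prenyl = 3‑methylbut‑2‑enyl
- ArA = 2,4,6‑tris(MOM‑oxy)‑3,5‑diprenylphenyl
- ArL = 3,5‑diallyl‑2,4,6‑tris(MOM‑oxy)phenyl

## Route

Step 1
Reactants: 1 diethyl oxalate; 2 but‑3‑en‑1‑ylmagnesium bromide
Product: 4 ethyl 2‑oxohex‑5‑enoate, via bromomagnesium hemiketal alkoxide 3 (not isolated)
Conditions: 2 added to 1 (1.5 equiv), THF/Et2O, −78 °C; aqueous quench at −78 °C
Reagents that add atoms: none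
Why: Grignard mono‑acylation of an oxalate diester works because adduct 3 survives at −78 °C until the quench, so the α‑keto ester appears only when no Grignard reagent is left and a second addition cannot occur.

Step 2
Reactants: 4 ethyl 2‑oxohex‑5‑enoate
Product: 5 ethyl (2S)‑2‑hydroxyhex‑5‑enoate
Conditions: (S)‑selective ketoreductase (NADPH‑dependent oxidoreductase, EC 1.1.1), NADP+ (cat.), iPrOH (10 vol%), KH2PO4/K2HPO4 buffer pH 7.0, 30 °C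
Reagents that add atoms: none
Why: In this asymmetric biocatalytic ketone reduction the ketoreductase binds the activated, prochiral α‑keto ester in one orientation and delivers hydride from NADPH to its Re face, which sets the only stereocentre as (S) (typically >99% ee), while the same enzyme regenerates NADPH from propan‑2‑ol.

Step 3
Reactants: 6 4‑bromobenzene‑1,3‑diol (4‑bromoresorcinol)
Product: 7 2‑bromo‑5‑(methoxymethoxy)phenol
Conditions: MOMCl (1.0 equiv, slow addition), iPr2NEt, CH2Cl2/THF, 0 °C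
Reagents that add atoms: chloromethyl methyl ether (MOMCl), COCCl
Why: This Williamson‑type O‑alkylation is under steric control, because the hydroxyl para to bromine is open while the one next to bromine is shielded and gives the less nucleophilic phenoxide, so one equivalent gives mainly 7, which chromatography frees from the regioisomer and the bis‑ether.

Step 4
Reactants: 5 ethyl (2S)‑2‑hydroxyhex‑5‑enoate; 7 2‑bromo‑5‑(methoxymethoxy)phenol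
Product: 9 ethyl (2R)‑2‑[2‑bromo‑5‑(methoxymethoxy)phenoxy]hex‑5‑enoate, via alkoxyphosphonium ion 8 (not isolated)
Conditions: PPh3, DIAD, toluene, 0 °C → rt
Reagents that add atoms: none
Why: In this Mitsunobu etherification the acidic o‑bromophenol displaces the activated oxygen of 8 by SN2 with clean inversion, (S) → (R), and α‑hydroxy esters are among the best‑behaved secondary alcohols for this reaction.

Step 5
Reactants: 9 ethyl (2R)‑2‑[2‑bromo‑5‑(methoxymethoxy)phenoxy]hex‑5‑enoate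
Product: 11 (3R)‑3‑[2‑bromo‑5‑(methoxymethoxy)phenoxy]‑2‑methylhept‑6‑en‑2‑ol, via methyl ketone 10 (not isolated)
Conditions: MeMgBr (3.5 equiv), THF, −40 → 0 °C; aqueous work‑up
Reagents that add atoms: methylmagnesium bromide, C[Mg]Br
Why: In this double Grignard addition to the only ester, addition to ester and ketone outruns enolisation at low temperature so the (R) centre is kept, and the aryl bromide, the MOM ether and the alkene are inert to MeMgBr.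

Step 6
Reactants: 11 (3R)‑3‑[2‑bromo‑5‑(methoxymethoxy)phenoxy]‑2‑methylhept‑6‑en‑2‑ol
Product: 12 {[(3R)‑3‑[2‑bromo‑5‑(methoxymethoxy)phenoxy]‑2‑methylhept‑6‑en‑2‑yl]oxy}triethylsilane
Conditions: Et3SiOTf (1.2 equiv), 2,6‑lutidine, CH2Cl2, −78 → 0 °C
Reagents that add atoms: triethylsilyl trifluoromethanesulfonate, CC[Si](CC)(CC)OS(=O)(=O)C(F)(F)F
Why: Silyl triflate silylation caps even a hindered tertiary alcohol faster than it touches the aryl MOM acetal, and it removes the acidic and nucleophilic OH before the organolithium and enolate steps.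

Step 7
Reactants: 12 {[(3R)‑3‑[2‑bromo‑5‑(methoxymethoxy)phenoxy]‑2‑methylhept‑6‑en‑2‑yl]oxy}triethylsilane
Product: 14 methyl 4‑(methoxymethoxy)‑2‑{[(3R)‑2‑methyl‑2‑(triethylsilyloxy)hept‑6‑en‑3‑yl]oxy}benzoate, via aryllithium 13 (not isolated)
Conditions: n‑BuLi (1.05 equiv), THF, −78 °C, 15 min; ClCO2Me (3 equiv), −78 °C → rt
Reagents that add atoms: methyl chloroformate, COC(=O)Cl
Why: Bromine–lithium exchange followed by acylation fixes the carbon at the former C–Br site with no regiochemical doubt, and the excess chloroformate together with the bulky ortho ether suppresses diaryl ketone formation.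

Step 8
Reactants: 14 methyl 4‑(methoxymethoxy)‑2‑{[(3R)‑2‑methyl‑2‑(triethylsilyloxy)hept‑6‑en‑3‑yl]oxy}benzoate
Product: 16 methyl 4‑(methoxymethoxy)‑2‑{[(3R)‑2‑methyl‑6‑oxo‑2‑(triethylsilyloxy)hexan‑3‑yl]oxy}benzoate, via vicinal diol 15 (not isolated)
Conditions: OsO4 (2 mol%), NaIO4 (4 equiv), 2,6‑lutidine, dioxane/H2O 3:1, rt
Reagents that add atoms: osmium tetroxide, O=[Os](=O)(=O)=O (transfers oxygen to the alkene); sodium periodate, [Na+].[O-]I(=O)(=O)=O (re‑oxidant that refills it)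
Why: Lemieux–Johnson oxidative cleavage acts on the single alkene in the molecule, and the lutidine buffer keeps the medium neutral for the MOM and TES groups and prevents over‑oxidation.

Step 9
Reactants: 17 benzene‑1,3,5‑triol (phloroglucinol)
Product: 18 1,3,5‑tris(methoxymethoxy)benzene
Conditions: NaH (3.6 equiv), MOMCl (3.6 equiv), DMF, 0 °C → rt
Reagents that add atoms: chloromethyl methyl ether (MOMCl), COCCl
Why: This threefold Williamson‑type O‑alkylation with a hard electrophile goes at oxygen only, and the MOM groups serve later as ortho‑lithiation directors and leave under mild acid.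

Step 10
Reactants: 18 1,3,5‑tris(methoxymethoxy)benzene; 19 1‑bromo‑3‑methylbut‑2‑ene (prenyl bromide)
Product: 21 1,3,5‑tris(methoxymethoxy)‑2‑prenylbenzene, via 2,4,6‑tris(methoxymethoxy)phenyllithium 20 (not isolated)
Conditions: n‑BuLi (1.1 equiv), THF, 0 °C, 1 h; 19, −78 °C → rt
Reagents that add atoms: none
Why: Directed ortho‑metalation takes place at a C–H flanked by two chelating MOM ethers, and SN2 alkylation of the aryllithium by the primary allylic bromide gives the linear prenyl group.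

Step 11
Reactants: 21 1,3,5‑tris(methoxymethoxy)‑2‑prenylbenzene; 19 1‑bromo‑3‑methylbut‑2‑ene
Product: 23 1,3,5‑tris(methoxymethoxy)‑2,4‑diprenylbenzene, via monoprenyl aryllithium 22 (not isolated)
Conditions: n‑BuLi (1.1 equiv), THF, 0 °C, 1 h; 19, −78 °C → rt
Reagents that add atoms: none
Why: This is a second directed ortho‑metalation/alkylation, in which the two remaining ring C–H positions are equivalent and doubly MOM‑flanked, so chelation‑controlled ring lithiation beats deprotonation of the prenyl CH2.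

Step 12
Reactants: 23 1,3,5‑tris(methoxymethoxy)‑2,4‑diprenylbenzene; 16 methyl 4‑(methoxymethoxy)‑2‑{[(3R)‑2‑methyl‑6‑oxo‑2‑(triethylsilyloxy)hexan‑3‑yl]oxy}benzoate
Product: 25 methyl 2‑{[(3R)‑6‑ArA‑6‑hydroxy‑2‑methyl‑2‑(TES‑oxy)hexan‑3‑yl]oxy}‑4‑(MOM‑oxy)benzoate (C6 epimers), via diprenyl aryllithium 24 (not isolated)
Conditions: 23 (1.3 equiv), n‑BuLi (1.25 equiv), THF, 0 °C, 1 h; 16 (1.0 equiv), −78 °C; H2O
Reagents that add atoms: none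
Why: Directed ortho‑metalation at the last ring C–H is followed by 1,2‑addition to the aldehyde, which at −78 °C is far faster than attack on the hindered electron‑rich benzoate, and the new carbinol centre forms unselectively but is erased in step 13.

Step 13
Reactants: 25 methyl 2‑{[(3R)‑6‑ArA‑6‑hydroxy‑2‑methyl‑2‑(TES‑oxy)hexan‑3‑yl]oxy}‑4‑(MOM‑oxy)benzoate
Product: 26 methyl 2‑{[(3R)‑6‑ArA‑2‑methyl‑6‑oxo‑2‑(TES‑oxy)hexan‑3‑yl]oxy}‑4‑(MOM‑oxy)benzoate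
Conditions: Dess–Martin periodinane (1.3 equiv), NaHCO3, CH2Cl2, 0 °C → rt
Reagents that add atoms: none
Why: Dess–Martin oxidation turns the electron‑rich benzylic alcohol into the aryl ketone under buffered neutral conditions that leave the prenyl alkenes, the MOM acetals and the TES ether alone.

Step 14
Reactants: 26 methyl 2‑{[(3R)‑6‑ArA‑2‑methyl‑6‑oxo‑2‑(TES‑oxy)hexan‑3‑yl]oxy}‑4‑(MOM‑oxy)benzoate
Product: 27 (2R)‑4‑(ArA‑carbonyl)‑8‑(MOM‑oxy)‑2‑[2‑(TES‑oxy)propan‑2‑yl]‑3,4‑dihydro‑1‑benzoxepin‑5(2H)‑one (C4 epimers/enol)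
Conditions: LiN(SiMe3)2 (3 equiv), THF, −78 °C → rt (40 °C if slow); AcOH quench
Reagents that add atoms: none
Why: In this intramolecular Claisen (Dieckmann‑type) condensation the only enolisable position of 26 attacks the tethered benzoate in a seven‑membered closure modelled on the Dieckmann route to 1‑benzoxepin‑5‑ones, deprotonation of the 1,3‑diketone drives it, and the C–H of the (R) centre is not acidic.

Step 15
Reactants: 27 (2R)‑4‑(ArA‑carbonyl)‑8‑(MOM‑oxy)‑2‑[2‑(TES‑oxy)propan‑2‑yl]‑3,4‑dihydro‑1‑benzoxepin‑5(2H)‑one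
Product: 29 CNP0328977.2 (R enantiomer), via free polyphenol diketone 28 (not isolated)
Conditions: 1.25 M HCl in MeOH, 45 °C
Reagents that add atoms: none
Why: Acid‑catalysed methanolysis of the four MOM acetals and the TES ether is followed by cyclodehydration of the o‑hydroxyaryl 1,3‑diketone (the closing stage of a Baker–Venkataraman‑type flavone synthesis), where ring A is symmetric so either ortho hydroxyl gives the same chromone, dilute methanolic HCl is the usual MOM removal for prenylated flavonoids, and the (R) centre is not touched.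

## Compound list
1 | diethyl oxalate | CCOC(=O)C(=O)OCC | starting material
2 | but‑3‑en‑1‑ylmagnesium bromide | C=CCC[Mg]Br | starting material
3 | bromomagnesium hemiketal alkoxide (ethyl 2‑(bromomagnesiooxy)‑2‑ethoxyhex‑5‑enoate, racemic) | C=CCCC(OCC)(O[Mg]Br)C(=O)OCC | intermediate
4 | ethyl 2‑oxohex‑5‑enoate | C=CCCC(=O)C(=O)OCC | intermediate
5 | ethyl (2S)‑2‑hydroxyhex‑5‑enoate | C=CCC[C@H](O)C(=O)OCC | intermediate
6 | 4‑bromobenzene‑1,3‑diol | Oc1ccc(Br)c(O)c1 | starting material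
7 | 2‑bromo‑5‑(methoxymethoxy)phenol | COCOc1ccc(Br)c(O)c1 | intermediate
8 | alkoxyphosphonium ion, [(2S)‑1‑ethoxy‑1‑oxohex‑5‑en‑2‑yl]oxy(triphenyl)phosphonium | C=CCC[C@H](O[P+](c1ccccc1)(c1ccccc1)c1ccccc1)C(=O)OCC | intermediate
9 | ethyl (2R)‑2‑[2‑bromo‑5‑(methoxymethoxy)phenoxy]hex‑5‑enoate | C=CCC[C@@H](Oc1cc(OCOC)ccc1Br)C(=O)OCC | intermediate
10 | methyl ketone, (3R)‑3‑[2‑bromo‑5‑(methoxymethoxy)phenoxy]hept‑6‑en‑2‑one | C=CCC[C@@H](Oc1cc(OCOC)ccc1Br)C(C)=O | intermediate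
11 | (3R)‑3‑[2‑bromo‑5‑(methoxymethoxy)phenoxy]‑2‑methylhept‑6‑en‑2‑ol | C=CCC[C@@H](Oc1cc(OCOC)ccc1Br)C(C)(C)O | intermediate
12 | TES ether of 11 | C=CCC[C@@H](Oc1cc(OCOC)ccc1Br)C(C)(C)O[Si](CC)(CC)CC | intermediate
13 | aryllithium from 12 (Li in place of Br) | C=CCC[C@@H](Oc1cc(OCOC)ccc1[Li])C(C)(C)O[Si](CC)(CC)CC | intermediate
14 | methyl 4‑(methoxymethoxy)‑2‑{[(3R)‑2‑methyl‑2‑(triethylsilyloxy)hept‑6‑en‑3‑yl]oxy}benzoate | C=CCC[C@@H](Oc1cc(OCOC)ccc1C(=O)OC)C(C)(C)O[Si](CC)(CC)CC | intermediate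
15 | vicinal diol from 14 (6,7‑diol, C6 epimers) | OCC(O)CC[C@@H](Oc1cc(OCOC)ccc1C(=O)OC)C(C)(C)O[Si](CC)(CC)CC | intermediate
16 | methyl 4‑(methoxymethoxy)‑2‑{[(3R)‑2‑methyl‑6‑oxo‑2‑(triethylsilyloxy)hexan‑3‑yl]oxy}benzoate | O=CCC[C@@H](Oc1cc(OCOC)ccc1C(=O)OC)C(C)(C)O[Si](CC)(CC)CC | intermediate
17 | benzene‑1,3,5‑triol (phloroglucinol) | Oc1cc(O)cc(O)c1 | starting material
18 | 1,3,5‑tris(methoxymethoxy)benzene | COCOc1cc(OCOC)cc(OCOC)c1 | intermediate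
19 | 1‑bromo‑3‑methylbut‑2‑ene (prenyl bromide) | CC(C)=CCBr | starting material
20 | 2,4,6‑tris(methoxymethoxy)phenyllithium | [Li]c1c(OCOC)cc(OCOC)cc1OCOC | intermediate
21 | 1,3,5‑tris(methoxymethoxy)‑2‑prenylbenzene | CC(C)=CCc1c(OCOC)cc(OCOC)cc1OCOC | intermediate
22 | 2,4,6‑tris(methoxymethoxy)‑3‑prenylphenyllithium | CC(C)=CCc1c(OCOC)c([Li])c(OCOC)cc1OCOC | intermediate
23 | 1,3,5‑tris(methoxymethoxy)‑2,4‑diprenylbenzene | CC(C)=CCc1c(OCOC)c(CC=C(C)C)c(OCOC)cc1OCOC | intermediate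
24 | 2,4,6‑tris(methoxymethoxy)‑3,5‑diprenylphenyllithium (ArA–Li) | CC(C)=CCc1c(OCOC)c(CC=C(C)C)c(OCOC)c([Li])c1OCOC | intermediate
25 | methyl 2‑{[(3R)‑6‑ArA‑6‑hydroxy‑2‑methyl‑2‑(TES‑oxy)hexan‑3‑yl]oxy}‑4‑(MOM‑oxy)benzoate (C6 epimers) | COCOc1c(CC=C(C)C)c(OCOC)c(CC=C(C)C)c(OCOC)c1C(O)CC[C@@H](Oc1cc(OCOC)ccc1C(=O)OC)C(C)(C)O[Si](CC)(CC)CC | intermediate
26 | methyl 2‑{[(3R)‑6‑ArA‑2‑methyl‑6‑oxo‑2‑(TES‑oxy)hexan‑3‑yl]oxy}‑4‑(MOM‑oxy)benzoate | COCOc1c(CC=C(C)C)c(OCOC)c(CC=C(C)C)c(OCOC)c1C(=O)CC[C@@H](Oc1cc(OCOC)ccc1C(=O)OC)C(C)(C)O[Si](CC)(CC)CC | intermediate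
27 | (2R)‑4‑(ArA‑carbonyl)‑8‑(MOM‑oxy)‑2‑[2‑(TES‑oxy)propan‑2‑yl]‑3,4‑dihydro‑1‑benzoxepin‑5(2H)‑one (C4 epimers/enol) | COCOc1c(CC=C(C)C)c(OCOC)c(CC=C(C)C)c(OCOC)c1C(=O)C1C[C@H](C(C)(C)O[Si](CC)(CC)CC)Oc2cc(OCOC)ccc2C1=O | intermediate
28 | (2R)‑8‑hydroxy‑2‑(2‑hydroxypropan‑2‑yl)‑4‑(2,4,6‑trihydroxy‑3,5‑diprenylbenzoyl)‑3,4‑dihydro‑1‑benzoxepin‑5(2H)‑one | CC(C)=CCc1c(O)c(CC=C(C)C)c(O)c(C(=O)C2C[C@H](C(C)(C)O)Oc3cc(O)ccc3C2=O)c1O | intermediate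
29 | CNP0328977.2: 5,7,4'‑trihydroxy‑6,8‑diprenylflavone whose C3 and 2'‑O are bridged by CH2–CH[C(CH3)2OH], (R) at the bridge CH | CC(C)=CCc1c(O)c(CC=C(C)C)c2oc3c(c(=O)c2c1O)C[C@H](C(C)(C)O)Oc1cc(O)ccc1-3 | target

## Count and risks
Total steps: 15. Longest linear sequence: 11 (steps 1, 2, 4, 5, 6, 7, 8, 12, 13, 14, 15).

**Step 12.** The hexasubstituted, basic aryllithium may enolise aldehyde 16 instead of adding to it. The fallback forms ring D before the union and gives the aryllithium only a small, non‑enolisable electrophile. It sets out from 16 and 23 and comes back at 27.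
- Aldehyde 16 is oxidised (NaClO2, NaH2PO4, 2‑methylbut‑2‑ene, tBuOH/H2O) to (4R)‑4‑[2‑(methoxycarbonyl)‑5‑(MOM‑oxy)phenoxy]‑5‑methyl‑5‑(TES‑oxy)hexanoic acid F1.
- MeI/K2CO3 in DMF converts F1 into methyl (4R)‑4‑[2‑(methoxycarbonyl)‑5‑(MOM‑oxy)phenoxy]‑5‑methyl‑5‑(TES‑oxy)hexanoate F2.
- Dieckmann condensation (KOtBu, THF, 0 °C → rt) gives methyl (2R)‑8‑(MOM‑oxy)‑5‑oxo‑2‑[2‑(TES‑oxy)propan‑2‑yl]‑2,3,4,5‑tetrahydro‑1‑benzoxepine‑4‑carboxylate F3.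
- Krapcho demethoxycarbonylation (LiCl, wet DMSO, 140 °C) gives (2R)‑8‑(MOM‑oxy)‑2‑[2‑(TES‑oxy)propan‑2‑yl]‑3,4‑dihydro‑1‑benzoxepin‑5(2H)‑one F4.
- Separately, 23 is lithiated to 24 as before and quenched with DMF to give 2,4,6‑tris(MOM‑oxy)‑3,5‑diprenylbenzaldehyde F5.
- The enolate of F4 (LiN(iPr)2, THF, −78 °C) adds to F5 to give (2R)‑4‑[ArA(hydroxy)methyl]‑8‑(MOM‑oxy)‑2‑[2‑(TES‑oxy)propan‑2‑yl]‑3,4‑dihydro‑1‑benzoxepin‑5(2H)‑one F6.
- Dess–Martin oxidation of F6 gives 27.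

**Step 14.** The seven‑membered closure of a hindered ketone enolate onto an electron‑rich benzoate may stall. The fallback replaces the ester electrophile by an aldehyde, so the ring is closed by aldol addition and then oxidised. It sets out from 26 and comes back at 27.
- LiAlH4 (THF, 0 °C) reduces the ester and the ketone of 26 to (4R)‑1‑ArA‑4‑[2‑(hydroxymethyl)‑5‑(MOM‑oxy)phenoxy]‑5‑methyl‑5‑(TES‑oxy)hexan‑1‑ol F7.
- Dess–Martin periodinane (3 equiv, NaHCO3, CH2Cl2) gives 2‑{[(3R)‑6‑ArA‑2‑methyl‑6‑oxo‑2‑(TES‑oxy)hexan‑3‑yl]oxy}‑4‑(MOM‑oxy)benzaldehyde F8.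
- LiN(SiMe3)2 (1.1 equiv, THF, −78 °C) closes ring D by intramolecular aldol addition to ArA (2R)‑5‑hydroxy‑8‑(MOM‑oxy)‑2‑[2‑(TES‑oxy)propan‑2‑yl]‑2,3,4,5‑tetrahydro‑1‑benzoxepin‑4‑yl ketone F9.
- A second Dess–Martin oxidation gives 27.

**Step 15.** Acid may add the free ortho phenols across the prenyl alkenes to form chromans. The fallback carries allyl groups, which resist protonation, through the acid step and converts them into prenyl groups afterwards under neutral conditions. It sets out from 18 and 16 and comes back at 29.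
- Lithiation of 18 to 20 and alkylation with allyl bromide gives 2‑allyl‑1,3,5‑tris(MOM‑oxy)benzene F10.
- n‑BuLi converts F10 into 3‑allyl‑2,4,6‑tris(MOM‑oxy)phenyllithium F11, which allyl bromide converts into 2,4‑diallyl‑1,3,5‑tris(MOM‑oxy)benzene F12.
- n‑BuLi then gives 3,5‑diallyl‑2,4,6‑tris(MOM‑oxy)phenyllithium F13.
- F13 adds to 16 at −78 °C to give methyl 2‑{[(3R)‑6‑ArL‑6‑hydroxy‑2‑methyl‑2‑(TES‑oxy)hexan‑3‑yl]oxy}‑4‑(MOM‑oxy)benzoate F14.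
- Dess–Martin oxidation gives methyl 2‑{[(3R)‑6‑ArL‑2‑methyl‑6‑oxo‑2‑(TES‑oxy)hexan‑3‑yl]oxy}‑4‑(MOM‑oxy)benzoate F15.
- LiN(SiMe3)2 gives (2R)‑4‑(ArL‑carbonyl)‑8‑(MOM‑oxy)‑2‑[2‑(TES‑oxy)propan‑2‑yl]‑3,4‑dihydro‑1‑benzoxepin‑5(2H)‑one F16.
- Methanolic HCl passes through (2R)‑4‑(3,5‑diallyl‑2,4,6‑trihydroxybenzoyl)‑8‑hydroxy‑2‑(2‑hydroxypropan‑2‑yl)‑3,4‑dihydro‑1‑benzoxepin‑5(2H)‑one F17 to the 6,8‑diallyl analogue of the target F18.
- Double cross‑metathesis of F18 with 2‑methylbut‑2‑ene (second‑generation Grubbs catalyst, CH2Cl2, 40 °C) gives 29.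

## Further compounds
F1 | step 12 | (4R)‑4‑[2‑(methoxycarbonyl)‑5‑(MOM‑oxy)phenoxy]‑5‑methyl‑5‑(TES‑oxy)hexanoic acid | OC(=O)CC[C@@H](Oc1cc(OCOC)ccc1C(=O)OC)C(C)(C)O[Si](CC)(CC)CC
F2 | step 12 | methyl (4R)‑4‑[2‑(methoxycarbonyl)‑5‑(MOM‑oxy)phenoxy]‑5‑methyl‑5‑(TES‑oxy)hexanoate | COC(=O)CC[C@@H](Oc1cc(OCOC)ccc1C(=O)OC)C(C)(C)O[Si](CC)(CC)CC
F3 | step 12 | methyl (2R)‑8‑(MOM‑oxy)‑5‑oxo‑2‑[2‑(TES‑oxy)propan‑2‑yl]‑2,3,4,5‑tetrahydro‑1‑benzoxepine‑4‑carboxylate | COC(=O)C1C[C@H](C(C)(C)O[Si](CC)(CC)CC)Oc2cc(OCOC)ccc2C1=O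
F4 | step 12 | (2R)‑8‑(MOM‑oxy)‑2‑[2‑(TES‑oxy)propan‑2‑yl]‑3,4‑dihydro‑1‑benzoxepin‑5(2H)‑one | O=C1CC[C@H](C(C)(C)O[Si](CC)(CC)CC)Oc2cc(OCOC)ccc12
F5 | step 12 | 2,4,6‑tris(MOM‑oxy)‑3,5‑diprenylbenzaldehyde | COCOc1c(CC=C(C)C)c(OCOC)c(CC=C(C)C)c(OCOC)c1C=O
F6 | step 12 | (2R)‑4‑[ArA(hydroxy)methyl]‑8‑(MOM‑oxy)‑2‑[2‑(TES‑oxy)propan‑2‑yl]‑3,4‑dihydro‑1‑benzoxepin‑5(2H)‑one | COCOc1c(CC=C(C)C)c(OCOC)c(CC=C(C)C)c(OCOC)c1C(O)C1C[C@H](C(C)(C)O[Si](CC)(CC)CC)Oc2cc(OCOC)ccc2C1=O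
F7 | step 14 | (4R)‑1‑ArA‑4‑[2‑(hydroxymethyl)‑5‑(MOM‑oxy)phenoxy]‑5‑methyl‑5‑(TES‑oxy)hexan‑1‑ol | COCOc1c(CC=C(C)C)c(OCOC)c(CC=C(C)C)c(OCOC)c1C(O)CC[C@@H](Oc1cc(OCOC)ccc1CO)C(C)(C)O[Si](CC)(CC)CC
F8 | step 14 | 2‑{[(3R)‑6‑ArA‑2‑methyl‑6‑oxo‑2‑(TES‑oxy)hexan‑3‑yl]oxy}‑4‑(MOM‑oxy)benzaldehyde | COCOc1c(CC=C(C)C)c(OCOC)c(CC=C(C)C)c(OCOC)c1C(=O)CC[C@@H](Oc1cc(OCOC)ccc1C=O)C(C)(C)O[Si](CC)(CC)CC
F9 | step 14 | ArA (2R)‑5‑hydroxy‑8‑(MOM‑oxy)‑2‑[2‑(TES‑oxy)propan‑2‑yl]‑2,3,4,5‑tetrahydro‑1‑benzoxepin‑4‑yl ketone | COCOc1c(CC=C(C)C)c(OCOC)c(CC=C(C)C)c(OCOC)c1C(=O)C1C[C@H](C(C)(C)O[Si](CC)(CC)CC)Oc2cc(OCOC)ccc2C1O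
F10 | step 15 | 2‑allyl‑1,3,5‑tris(MOM‑oxy)benzene | C=CCc1c(OCOC)cc(OCOC)cc1OCOC
F11 | step 15 | 3‑allyl‑2,4,6‑tris(MOM‑oxy)phenyllithium | C=CCc1c(OCOC)c([Li])c(OCOC)cc1OCOC
F12 | step 15 | 2,4‑diallyl‑1,3,5‑tris(MOM‑oxy)benzene | C=CCc1c(OCOC)c(CC=C)c(OCOC)cc1OCOC
F13 | step 15 | 3,5‑diallyl‑2,4,6‑tris(MOM‑oxy)phenyllithium | C=CCc1c(OCOC)c(CC=C)c(OCOC)c([Li])c1OCOC
F14 | step 15 | methyl 2‑{[(3R)‑6‑ArL‑6‑hydroxy‑2‑methyl‑2‑(TES‑oxy)hexan‑3‑yl]oxy}‑4‑(MOM‑oxy)benzoate | COCOc1c(CC=C)c(OCOC)c(CC=C)c(OCOC)c1C(O)CC[C@@H](Oc1cc(OCOC)ccc1C(=O)OC)C(C)(C)O[Si](CC)(CC)CC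
F15 | step 15 | methyl 2‑{[(3R)‑6‑ArL‑2‑methyl‑6‑oxo‑2‑(TES‑oxy)hexan‑3‑yl]oxy}‑4‑(MOM‑oxy)benzoate | COCOc1c(CC=C)c(OCOC)c(CC=C)c(OCOC)c1C(=O)CC[C@@H](Oc1cc(OCOC)ccc1C(=O)OC)C(C)(C)O[Si](CC)(CC)CC
F16 | step 15 | (2R)‑4‑(ArL‑carbonyl)‑8‑(MOM‑oxy)‑2‑[2‑(TES‑oxy)propan‑2‑yl]‑3,4‑dihydro‑1‑benzoxepin‑5(2H)‑one | COCOc1c(CC=C)c(OCOC)c(CC=C)c(OCOC)c1C(=O)C1C[C@H](C(C)(C)O[Si](CC)(CC)CC)Oc2cc(OCOC)ccc2C1=O
F17 | step 15 | (2R)‑4‑(3,5‑diallyl‑2,4,6‑trihydroxybenzoyl)‑8‑hydroxy‑2‑(2‑hydroxypropan‑2‑yl)‑3,4‑dihydro‑1‑benzoxepin‑5(2H)‑one | C=CCc1c(O)c(CC=C)c(O)c(C(=O)C2C[C@H](C(C)(C)O)Oc3cc(O)ccc3C2=O)c1O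
F18 | step 15 | 6,8‑diallyl analogue of the target | C=CCc1c(O)c(CC=C)c2oc3c(c(=O)c2c1O)C[C@H](C(C)(C)O)Oc1cc(O)ccc1-3
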